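Ring B of asplenetin carries oxygen on C3', C4' and C5', set between two unsubstituted carbons, C2' and C6'. That pattern is read as 3,4-dimethoxyfuran, whose four carbons become C2'–C5' and whose ring oxygen becomes the C5' hydroxyl, joined to a two-carbon alkyne that supplies C1' and C6'. The A/C chromone is therefore built first, with the 3-methylbutyl chain on C3 and a terminal ethynyl group on C2, and ring B is closed last. One Diels–Alder addition to the alkyne followed by acid opening of the oxygen bridge forms both new C–C bonds and the phenol. The precursor is 2-ethynyl-5,7-dimethoxy-3-(3-methylbutyl)chromen-4-one; BBr3 then removes the four methyl ethers.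

Key step: step 5

Remark: ring B is labelled so that C1' is bonded to C2 of the chromone and C5' is the carbon that keeps the furan oxygen; 3,4-dimethoxyfuran is taken as a purchasable reagent.

Step 1
Reactants: 1 5-methylhexanoic acid; 2 1,3,5-trimethoxybenzene
Product: 5 1-(2-hydroxy-4,6-dimethoxyphenyl)-5-methylhexan-1-one, via acid chloride 3 (not isolated), via trimethoxyphenyl ketone 4 (not isolated)
Conditions: (COCl)2, DMF (cat.), CH2Cl2, 0 °C to rt, evaporate; then 2, AlCl3 (3 equiv), CH2Cl2, 0 to 40 °C; HCl (aq) work-up
Reagents that add atoms: none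
Why: Friedel–Crafts acylation of the symmetrical, strongly activated arene can give only one ketone, and AlCl3 chelated to the new carbonyl should cleave one ortho methyl ether under these mild conditions, so acid chloride formation, acylation and selective ortho-demethylation run as one operation.

Step 2
Reactants: 5 1-(2-hydroxy-4,6-dimethoxyphenyl)-5-methylhexan-1-one; 6 diethyl oxalate
Product: 8 ethyl 5,7-dimethoxy-3-(3-methylbutyl)-4-oxo-4H-chromene-2-carboxylate, via diketo ester 7 (not isolated)
Conditions: NaOEt (4 equiv), 6 (3 equiv), EtOH, reflux; then HCl (conc.), EtOH, reflux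
Reagents that add atoms: none
Why: Crossed Claisen condensation of the phenoxide–enolate dianion with the non-enolisable oxalate should give the 2,4-dioxo ester, which under acid closes by attack of the phenol on the C2 ketone and loss of water, the classical chromone-2-carboxylate synthesis.

Step 3
Reactants: 8 ethyl 5,7-dimethoxy-3-(3-methylbutyl)-4-oxo-4H-chromene-2-carboxylate
Product: 9 2-(hydroxymethyl)-5,7-dimethoxy-3-(3-methylbutyl)chromen-4-one
Conditions: NaBH4 (2 equiv), MeOH/THF, 0 °C
Reagents that add atoms: none
Why: Borohydride reduction should touch only the ester, which is activated by the ring oxygen on its α-carbon, because the C4 carbonyl is a vinylogous ester deactivated by the 5- and 7-methoxy groups and the C2=C3 bond is tetrasubstituted.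

Step 4
Reactants: 9 2-(hydroxymethyl)-5,7-dimethoxy-3-(3-methylbutyl)chromen-4-one
Product: 11 2-ethynyl-5,7-dimethoxy-3-(3-methylbutyl)chromen-4-one, via chromone-2-carbaldehyde 10 (not isolated)
Conditions: MnO2 (10 equiv), THF, rt; then MeOH, K2CO3 (2 equiv), MeCOC(N2)P(O)(OMe)2 (1.3 equiv), 0 °C to rt
Reagents that add atoms: dimethyl (1-diazo-2-oxopropyl)phosphonate (Ohira–Bestmann reagent), CC(=O)C(=[N+]=[N-])P(=O)(OC)OC
Why: MnO2 oxidises the allylic-type primary alcohol to the aldehyde, and in the same flask the Seyferth–Gilbert homologation in its Ohira–Bestmann form (Horner–Wadsworth–Emmons addition of the diazophosphonate anion, loss of N2, 1,2-hydrogen shift of the alkylidene carbene) should convert this aldehyde, which has no α-hydrogen and behaves like an aryl aldehyde, into the terminal alkyne without isolating the hydration-prone aldehyde.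

Step 5
Reactants: 11 2-ethynyl-5,7-dimethoxy-3-(3-methylbutyl)chromen-4-one; 12 3,4-dimethoxyfuran
Product: 14 2-(3-hydroxy-4,5-dimethoxyphenyl)-5,7-dimethoxy-3-(3-methylbutyl)chromen-4-one, via oxanorbornadiene adduct 13 (not isolated)
Conditions: 12 (4 equiv), ZnI2 (1 equiv), CH2Cl2, sealed tube, 40 °C; then CF3CO2H (3 equiv), 0 °C to rt
Reagents that add atoms: none
Why: The known reaction type is Diels–Alder addition of a furan to an acceptor-conjugated alkyne followed by acid isomerisation of the 7-oxanorbornadiene to a phenol (established for ynones, propiolates and acetylenedicarboxylates, also with Lewis-acid promotion); the ethynylchromone is a vinylogous ynone and an untried member of that class, so ZnI2 is chelated between the C4 carbonyl and the 5-methoxy group to give C2 oxocarbenium character and make the ethynyl group behave like a Lewis-acid-bound ynone. Ring B is closed by an intermolecular (4+2) cycloaddition in which the symmetrical, electron-rich furan 12 forms C1'–C2' and C5'–C6' (concerted but asynchronous, bonding first at the terminal alkyne carbon) and leaves its oxygen as a C2'–O–C5' bridge in 13; the symmetry of the diene removes any regiochemical question at this stage. CF3CO2H then protonates the bridge oxygen, the C2'–O bond ionises to a cation spread over C2', C4' and C6' and stabilised by the C4' methoxy group, and loss of the C5' proton aromatises the ring with the oxygen kept on C5'. The selectivity needed is this direction of bridge opening: cleavage of C5'–O instead would put positive charge on C1', which bears the electron-poor, zinc-bound chromonyl group, so that path should be disfavoured and the hydroxyl should end meta to the chromone (3',4',5' pattern). The two bridgehead stereocentres of racemic 13 vanish on aromatisation, so no stereocentre has to be controlled.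

Step 6
Reactants: 14 2-(3-hydroxy-4,5-dimethoxyphenyl)-5,7-dimethoxy-3-(3-methylbutyl)chromen-4-one
Product: 15 asplenetin, 5,7-dihydroxy-3-(3-methylbutyl)-2-(3,4,5-trihydroxyphenyl)chromen-4-one
Conditions: BBr3 (10 equiv), CH2Cl2, −78 °C to rt; then MeOH, H2O
Reagents that add atoms: none
Why: BBr3 cleavage of aryl methyl ethers should remove all four methyl groups as bromomethane, while the chromone and the saturated side chain have no group that reacts.

Compound list
1 | 5-methylhexanoic acid | CC(C)CCCC(=O)O | starting material
2 | 1,3,5-trimethoxybenzene | COc1cc(OC)cc(OC)c1 | starting material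
3 | 5-methylhexanoyl chloride | CC(C)CCCC(=O)Cl | intermediate
4 | 5-methyl-1-(2,4,6-trimethoxyphenyl)hexan-1-one | CC(C)CCCC(=O)c1c(OC)cc(OC)cc1OC | intermediate
5 | 1-(2-hydroxy-4,6-dimethoxyphenyl)-5-methylhexan-1-one | CC(C)CCCC(=O)c1c(O)cc(OC)cc1OC | intermediate
6 | diethyl oxalate | CCOC(=O)C(=O)OCC | starting material
7 | ethyl 3-(2-hydroxy-4,6-dimethoxybenzoyl)-6-methyl-2-oxoheptanoate (racemic, enolisable) | CCOC(=O)C(=O)C(CCC(C)C)C(=O)c1c(O)cc(OC)cc1OC | intermediate
8 | ethyl 5,7-dimethoxy-3-(3-methylbutyl)-4-oxo-4H-chromene-2-carboxylate | CCOC(=O)c1oc2cc(OC)cc(OC)c2c(=O)c1CCC(C)C | intermediate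
9 | 2-(hydroxymethyl)-5,7-dimethoxy-3-(3-methylbutyl)chromen-4-one | CC(C)CCc1c(CO)oc2cc(OC)cc(OC)c2c1=O | intermediate
10 | 5,7-dimethoxy-3-(3-methylbutyl)-4-oxo-4H-chromene-2-carbaldehyde | CC(C)CCc1c(C=O)oc2cc(OC)cc(OC)c2c1=O | intermediate
11 | 2-ethynyl-5,7-dimethoxy-3-(3-methylbutyl)chromen-4-one | CC(C)CCc1c(C#C)oc2cc(OC)cc(OC)c2c1=O | intermediate
12 | 3,4-dimethoxyfuran | COc1cocc1OC | starting material
13 | 2-(5,6-dimethoxy-7-oxabicyclo[2.2.1]hepta-2,5-dien-2-yl)-5,7-dimethoxy-3-(3-methylbutyl)chromen-4-one (racemic, one enantiomer drawn; the two bridgehead configurations are tied to each other by the bicycle) | COC1=C(OC)[C@@H]2O[C@H]1C(c3oc4cc(OC)cc(OC)c4c(=O)c3CCC(C)C)=C2 | intermediate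
14 | 2-(3-hydroxy-4,5-dimethoxyphenyl)-5,7-dimethoxy-3-(3-methylbutyl)chromen-4-one | CC(C)CCc1c(-c2cc(O)c(OC)c(OC)c2)oc2cc(OC)cc(OC)c2c1=O | intermediate
15 | asplenetin, 5,7-dihydroxy-3-(3-methylbutyl)-2-(3,4,5-trihydroxyphenyl)chromen-4-one | CC(C)CCc1c(-c2cc(O)c(O)c(O)c2)oc2cc(O)cc(O)c2c1=O | target

Total step count: 6
Longest linear sequence: 6 steps (1 to 15)

Steps most likely to fail

Step 5. The alkyne is activated only through the pyranone and may not be electrophilic enough to undergo cycloaddition at temperatures the furan tolerates. Under zinc activation the addition may turn stepwise and stop after bond formation at the furan α-carbon, with re-aromatisation of the furan instead of ring closure. In the acid stage the bridge may open toward C5', the bis-enol ether may be hydrolysed, or the furan may oligomerise. The fallback uses known chemistry and brings ring B in preformed; it sets out from 5. O-Acylation with 3,4,5-trimethoxybenzoyl chloride (pyridine, DMAP, CH2Cl2) should give 3,5-dimethoxy-2-(5-methylhexanoyl)phenyl 3,4,5-trimethoxybenzoate F1. Baker–Venkataraman rearrangement (KOH, pyridine, 50 °C) should then give 1-(2-hydroxy-4,6-dimethoxyphenyl)-2-(3-methylbutyl)-3-(3,4,5-trimethoxyphenyl)propane-1,3-dione F2. Cyclodehydration (H2SO4 cat., AcOH, 100 °C) should give 5,7-dimethoxy-3-(3-methylbutyl)-2-(3,4,5-trimethoxyphenyl)chromen-4-one F3. BBr3 (CH2Cl2, −78 °C to rt) then cleaves all five methyl ethers, and the fallback comes back to the route at 15.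

Step 4. Under carbonate in methanol, methoxide may add to the newly formed conjugated alkyne or to C2 of the pyranone with ring opening, and the MnO2 oxidation may stall on this electron-poor allylic alcohol. The fallback sets out from 9 and replaces the protic phosphonate homologation by an aprotic silicon-based one. The oxidation is run on its own (MnO2, CH2Cl2, rt) and aldehyde 10 is isolated. Colvin homologation with lithiated trimethylsilyldiazomethane (Me3SiCHN2, LiN(iPr)2, THF, −78 to 0 °C) should then give the alkyne by addition to the aldehyde, Peterson-type loss of silanolate and 1,2-hydrogen shift of the alkylidene carbene, with no alkoxide present. The fallback comes back to the route at 11 and makes no compound outside the list (F0).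

Step 2. Enolisation and intermolecular C-acylation of the doubly ortho-substituted ketone may be slow and reversible, the phenoxide may be acylated on oxygen instead, and the ester may be hydrolysed in the acid stage. The fallback sets out from 5 and makes the C-acylation intramolecular. O-Acylation with ethyl chlorooxoacetate (pyridine, CH2Cl2, 0 °C) should give ethyl 3,5-dimethoxy-2-(5-methylhexanoyl)phenyl oxalate F4. KOtBu (THF, 0 °C) should then move the ethoxalyl group from oxygen to the α-carbon by a Baker–Venkataraman-type intramolecular Claisen condensation, which gives the same diketo ester 7. HCl in EtOH at reflux closes it to 8, where the fallback comes back to the route.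

Further compounds
F1 | step 5 | 3,5-dimethoxy-2-(5-methylhexanoyl)phenyl 3,4,5-trimethoxybenzoate | CC(C)CCCC(=O)c1c(OC)cc(OC)cc1OC(=O)c1cc(OC)c(OC)c(OC)c1
F2 | step 5 | 1-(2-hydroxy-4,6-dimethoxyphenyl)-2-(3-methylbutyl)-3-(3,4,5-trimethoxyphenyl)propane-1,3-dione (racemic, enolisable) | CC(C)CCC(C(=O)c1c(O)cc(OC)cc1OC)C(=O)c1cc(OC)c(OC)c(OC)c1
F3 | step 5 | 5,7-dimethoxy-3-(3-methylbutyl)-2-(3,4,5-trimethoxyphenyl)chromen-4-one | CC(C)CCc1c(-c2cc(OC)c(OC)c(OC)c2)oc2cc(OC)cc(OC)c2c1=O
F0 | step 4 | none | none
F4 | step 2 | ethyl 3,5-dimethoxy-2-(5-methylhexanoyl)phenyl oxalate | CCOC(=O)C(=O)Oc1cc(OC)cc(OC)c1C(=O)CCCC(C)C
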